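I decided to reckon each flask by one clock, the half-life of tris adduct, and to find the moment at which control passes to it.

| setting | north | south | epsilon | zeta |
|---|---|---|---|---|
| substrate | 0.94 M | 3 M | 0.80 M | 2.5 M |
| gas | 200 mM (held) | 200 mM (held) | 200 mM (held) | 200 mM (held) |
| remark | run made earlier | run made earlier |  |  |
| time |  |  | 15 min | 50 min |

| run | time / min | tris adduct / % | over-reaction product A / % |
|---|---|---|---|
| north | 1.00 | 1.7 | 0 |
| north | 2.50 | 8.0 | 0 |
| north | 5.00 | 24.9 | 8.9 |
| north | 8.00 | 41.6 | 23.2 |
| north | 10.0 | 45.1 | 39.6 |
| south | 0.833 | 0 | 1.1 |
| south | 1.50 | 0 | 0.8 |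
| south | 3.00 | 2.4 | 1.5 |
| south | 6.00 | 6.3 | 2.1 |
| south | 10.0 | 16.0 | 9.0 |

(standard deviation of a reading: 1 percentage point)

- at the start none of partner is dissolved
- steps under discussion: substrate + partner -> mono adduct; partner + mono adduct -> double product; partner + double product -> tris adduct; tris adduct -> over-reaction product A; tris adduct -> over-reaction product B; gas <-> partner
- the share counts what is present at the end, not what went on to other products

- which one finishes higher in share of tris adduct in all that became tris adduct or over-reaction product A ("neither" within 2 percentage points) (epsilon / zeta / neither)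
- share of tris adduct in all that became tris adduct or over-reaction product A, epsilon
- share of tris adduct in all that became tris adduct or over-reaction product A, zeta

Write T for tris adduct, A for over-reaction product A, and take the loss of T as first order with constant k.

The shortest rung is that loss. In the north run, from 5.00 min to 10.0 min, A rose against the time integral of T, which read as k = 0.165 min⁻¹. So the half-life of T, h = ln(2)/k, was 4.21 min.

The next rung is the feed F, the mean making of T plus A. It read 0.0796 M min⁻¹ in the north run and 0.0750 M min⁻¹ in the south run. The two were close at 3.19 times the substrate, so I took gas passage as the rate-limiting step.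

The crossing is charge over F: 10.0 min for epsilon and 33.3 min for zeta. After it, I let T simply decay and counted T plus A as the whole charge.

Epsilon starts its decay from the north run's last share and gets 23.6%. Zeta has no reading near its crossing, so as a rough start I took the south run's last T, 16.0% of the charge, and my estimate is 1.03%.

The forecast said: “Decay of tris is first order.” It gave 25% for epsilon and 2% for zeta, so epsilon; my own figures differ from these.

Epsilon finished at 27.4% and zeta at 0.331%, so epsilon stood higher.

    substrate + partner → mono adduct (k = 0.0530 M⁻¹ s⁻¹)
    partner + mono adduct → double product (k = 0.150 M⁻¹ s⁻¹)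
    partner + double product → tris adduct (k = 0.0800 M⁻¹ s⁻¹)
    tris adduct → over-reaction product A (k = 0.00270 s⁻¹)
    tris adduct → over-reaction product B (k = 4.10 × 10⁻⁶ s⁻¹)
    gas ⇌ partner, rate k6*(csat - [partner]) (kL = 0.0440 s⁻¹)

At 25.0 min, earlier than my crossing, zeta already held 18.3% T and 0.128% substrate. From there my h counts 5.94 half-lives and reckons T at 0.299%, against 0.330% in zeta at 50.0 min. The north run, with its time moved to epsilon's, shows a share of 29.8%. Over the 35.0 min up to zeta's time, h reckons that down to 0.0936%, and the north run with its time moved to zeta's shows 0.106%.

The data were generated by integration for an exercise.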